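**Retrosynthetic overview**

1. Target 41 ⇐ alcohol 35 + N-methylurocanic acid 39 (C8 ester); the C4 hemiketal comes from the methyl ketal and the C3 methyl ester from acid 33.
2. 33 ⇐ bridged 1,4-oxathiane S,S-dioxide 30. The strategy rests on the cis C5=C6 bond of the dihydrofuran ring O–C4–C5=C6–C7, flanked by the fully substituted C4 and C7: it is the alkene left when the six-membered C5–SO2–C6 ring loses SO2 (Ramberg–Bäcklund), and the same bond completes the ten-membered carbocycle.
3. 30 ⇐ chloro keto thiol 26: the eleven-membered ring is closed by S-alkylation of the C6 thiolate with the C5 chloride (a thiol on C5 would close onto the keto ester to a thiotetronic acid), then the oxathiane ring by transannular ketalisation C7–OH → C4.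
4. 26 ⇐ aldehyde ester 13: C3–C4 by enolate acylation, C6–S by thiolate opening of a C6–C7 epoxide, C7/C8 by isopropenyl addition, CBS reduction, directed epoxidation and inversion at C8; C2–C3 by Wittig homologation.
5. 13 ⇐ (R)-α-phellandrene 1 by ketene [2+2] addition and cyclobutanone cleavage (C1, C10, C14). Ring order: cyclohexene, eleven-membered thiacycle, oxathiane, contraction to the dihydrofuran.

Key step: step 20

Numbering: eunicellane numbering is used throughout (C1/C10 ring-fusion CH, C2 CH2, C3 CH–CO2Me, C4 ketal carbon, C5 and C6 the carbons on sulfur, C7 C(CH3)–O, C8 CH–O, C9 CH2, C11=C12 ring alkene, C14 CH–i-Pr).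

Assumption: C3 lies between the ester and the masked C4 ketone and can epimerise through the enol of the ring-opened keto ester, so its configuration in the target is taken to be the more stable one; it is set under equilibrating conditions in step 17 and can settle again in step 27.

**Route**

Step 1
Reactants: 1 (R)-(−)-α-phellandrene; 2 trichloroacetyl chloride
Product: 4 cis-fused dichlorocyclobutanone (C=O on C1; CCl2 on C10; four-membered ring anti to isopropyl), via dichloroketene 3 (not isolated)
Conditions: Zn dust, Et2O, ultrasound, 15–20 °C (2 added slowly)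
Reagents that add atoms: trichloroacetyl chloride (2), ClC(Cl)(Cl)C(Cl)=O
Why: Zinc dechlorinates 2 to dichloroketene, which adds in a ketene [2+2] cycloaddition to the disubstituted double bond of the diene, carbonyl carbon to the diene terminus C1, on the face anti to the isopropyl group, so that the new bonds at C1 and C10 are cis to each other and trans to C14.

Step 2
Reactants: 4 dichlorocyclobutanone
Product: 5 cyclobutanone
Conditions: Zn, AcOH, rt
Reagents that add atoms: none
Why: Reductive dehalogenation with zinc in acetic acid removes both α-chlorines and leaves the ring fusion and the trisubstituted alkene untouched.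

Step 3
Reactants: 5 cyclobutanone; 6 tert-butoxybis(dimethylamino)methane
Product: 7 enaminone (dimethylaminomethylidene on C9)
Conditions: 6 (1.5 equiv), toluene, 60 °C
Reagents that add atoms: tert-butoxybis(dimethylamino)methane (6), CN(C)C(OC(C)(C)C)N(C)C
Why: The only α-methylene of the ketone (C9) condenses with the aminal ester (enaminone formation), which brings in the future C8.

Step 4
Reactants: 7 enaminone
Product: 8 ester acetal (CO2Me on C1, CH2CH(OMe)2 on C10)
Conditions: p-TsOH·H2O, MeOH, reflux
Reagents that add atoms: methanol, CO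
Why: Acid methanolysis turns the enaminone into a masked β-formyl ketone, and strain-driven retro-Claisen cleavage of the cyclobutanone by methanol gives the C2 methyl ester and the C8 dimethyl acetal without touching C1 or C10.

Step 5
Reactants: 8 ester acetal; 9 methyl (triphenylphosphoranylidene)acetate
Product: 11 (E)-enoate acetal (C1–CH=CH–CO2Me), via aldehyde acetal 10 (not isolated)
Conditions: DIBAL-H, CH2Cl2, −78 °C; MeOH; then 9, −78 °C → rt
Reagents that add atoms: methyl (triphenylphosphoranylidene)acetate (9), COC(=O)C=P(c1ccccc1)(c1ccccc1)c1ccccc1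
Why: Partial reduction of the hindered ester by DIBAL-H stops at the aluminium hemiacetal, and the aldehyde set free on warming is trapped at once by the stabilised ylide in an E-selective Wittig reaction, which avoids epimerisation at C1.

Step 6
Reactants: 11 (E)-enoate acetal
Product: 12 saturated ester acetal (C1–CH2CH2CO2Me)
Conditions: H2 (1 atm), RhCl(PPh3)3 (5 mol%), benzene/EtOH, rt
Reagents that add atoms: none
Why: Homogeneous catalytic hydrogenation with RhCl(PPh3)3 reduces the disubstituted conjugated alkene and should leave the hindered trisubstituted ring alkene.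

Step 7
Reactants: 12 saturated ester acetal
Product: 13 ester aldehyde (C8 aldehyde)
Conditions: p-TsOH·H2O (cat.), acetone/H2O, rt
Reagents that add atoms: water, O
Why: Acid-catalysed acetal hydrolysis frees the C8 aldehyde while ester and alkene are inert.

Step 8
Reactants: 13 ester aldehyde; 14 isopropenylmagnesium bromide
Product: 15 allylic alcohols (both C8 epimers)
Conditions: 14, THF, −78 °C; then H2O
Reagents that add atoms: isopropenylmagnesium bromide (14), CC(=C)[Mg]Br
Why: Grignard addition to the aldehyde is far faster than to the ester at −78 °C; the remote ring stereocentres are not expected to control C8, so both epimers are taken on to the ketone.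

Step 9
Reactants: 15 allylic alcohols
Product: 16 isopropenyl ketone
Conditions: Dess–Martin periodinane, CH2Cl2, rt
Reagents that add atoms: none
Why: Dess–Martin oxidation gives the enone and removes the uncontrolled C8 centre.

Step 10
Reactants: 16 isopropenyl ketone
Product: 17 (8R)-allylic alcohol
Conditions: (S)-Me-CBS oxazaborolidine (20 mol%), catecholborane, toluene, −78 °C
Reagents that add atoms: none
Why: In the Corey–Bakshi–Shibata reduction the α-branched alkenyl group acts as the large and the C9 methylene as the small substituent, so the (S)-catalyst should deliver hydride to give the (8R)-alcohol under reagent control, and catecholborane at low temperature does not hydroborate the alkenes.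

Step 11
Reactants: 17 (8R)-allylic alcohol
Product: 18 erythro epoxy alcohol (C6–C7 epoxide)
Conditions: VO(acac)2 (5 mol%), t-BuOOH, CH2Cl2, 0 °C → rt
Reagents that add atoms: tert-butyl hydroperoxide, CC(C)(C)OO
Why: Hydroxyl-directed vanadium-catalysed epoxidation reacts only at the allylic alcohol, and allylic 1,2-strain between the C7 methyl group and the C9 chain in the metal alkoxide transition state sets C7 erythro to C8, which is the target configuration at C7.

Step 12
Reactants: 18 erythro epoxy alcohol
Product: 19 threo 4-nitrobenzoate (C8 inverted)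
Conditions: 4-nitrobenzoic acid, PPh3, DIAD, toluene, 0 °C → rt
Reagents that add atoms: 4-nitrobenzoic acid, OC(=O)c1ccc(cc1)[N+](=O)[O-]
Why: Mitsunobu esterification replaces the activated C8 oxygen by the carboxylate with SN2 inversion, which turns the erythro pair into the threo pair of the target; the acidic 4-nitrobenzoic acid is chosen because the carbinol is hindered.

Step 13
Reactants: 19 threo 4-nitrobenzoate
Product: 20 threo epoxy alcohol
Conditions: K2CO3 (cat.), MeOH, 0 °C
Reagents that add atoms: none
Why: Carbonate-catalysed transesterification cleaves the activated aryl ester quickly, the methyl ester is unchanged in methanol and the epoxide is inert.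

Step 14
Reactants: 20 threo epoxy alcohol
Product: 21 TBS ether
Conditions: TBSOTf, 2,6-lutidine, CH2Cl2, −78 °C
Reagents that add atoms: tert-butyldimethylsilyl triflate, CC(C)(C)[Si](C)(C)OS(=O)(=O)C(F)(F)F
Why: Silylation with the silyl triflate and a hindered base at low temperature protects the hindered secondary alcohol without opening the epoxide or enolising the ester.

Step 15
Reactants: 21 TBS ether; 22 triphenylmethanethiol
Product: 23 hydroxy trityl sulfide (C6–S–CPh3, C7–OH)
Conditions: 22, Cs2CO3 (cat.), MeOH/DMF, 50 °C
Reagents that add atoms: triphenylmethanethiol (22), SC(c1ccccc1)(c1ccccc1)c1ccccc1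
Why: The thiolate opens the 2,2-disubstituted epoxide by SN2 attack at the primary carbon C6, so the oxygen stays on C7 with its configuration, and sulfur enters as a base-stable, acid-labile thioether.

Step 16
Reactants: 23 hydroxy trityl sulfide; 24 2-chloro-N-methoxy-N-methylacetamide
Product: 25 chloro keto ester (C3 epimers)
Conditions: LDA (2.2 equiv), THF, −78 °C; 24, −78 → −40 °C; AcOH
Reagents that add atoms: 2-chloro-N-methoxy-N-methylacetamide (24), CON(C)C(=O)CCl
Why: The alkoxide/ester enolate dianion is C-acylated at C3 by the N-methoxy-N-methylamide (Claisen-type acylation), whose chelated tetrahedral intermediate survives until the quench so that the chloromethyl ketone appears only on work-up; C3 is formed as a configurationally labile β-keto ester centre.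

Step 17
Reactants: 25 chloro keto ester
Product: 28 bridged oxathiane methyl ketal (cyclic sulfide; C8 OTBS; methyl ester), via chloro keto thiol 26 (not isolated), via hemiketal 27 (not isolated)
Conditions: TFA (5%), Et3SiH, CH2Cl2, 0 °C; evaporate; slow addition to i-Pr2NEt, degassed MeOH (1 mM), rt; then PPTS (excess), 40 °C
Reagents that add atoms: methanol, CO
Why: Ionic detritylation frees the thiol under acid, where the chloro ketone is stable, then the thiolate closes the eleven-membered ring by fast intramolecular S-alkylation of the α-chloro ketone, the C7 hydroxyl adds across the ring to C4, and acid-catalysed ketalisation in methanol gives the methyl ketal, in which C4 is fixed by the bridge (C5 and C6 must lie on the same side) and C3 settles by enolisation to the more stable epimer.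

Step 18
Reactants: 28 bridged oxathiane methyl ketal
Product: 29 oxathiane S,S-dioxide methyl ester
Conditions: (NH4)6Mo7O24·4H2O (cat.), 30% H2O2, EtOH, 0 °C → rt
Reagents that add atoms: hydrogen peroxide, OO
Why: Molybdate-catalysed sulfide oxidation with hydrogen peroxide takes sulfur through the sulfoxide to the sulfone much faster than the hindered trisubstituted alkene is epoxidised.

Step 19
Reactants: 29 oxathiane S,S-dioxide methyl ester
Product: 30 oxathiane S,S-dioxide acid
Conditions: Me3SnOH, ClCH2CH2Cl, 80 °C; cold dilute HCl work-up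
Reagents that add atoms: trimethyltin hydroxide, C[Sn](C)(C)O
Why: Ester hydrolysis with Me3SnOH is mild and non-enolising, so C3 is not epimerised and the C4 ketal, which the neighbouring sulfone makes stable to acid, is not lost by β-elimination.

Step 20
Reactants: 30 oxathiane S,S-dioxide acid
Product: 33 dihydrofuran methyl ketal acid (C5=C6), via bromo sulfone 31 (not isolated), via episulfone 32 (not isolated)
Conditions: CBr2F2, KOH/Al2O3, t-BuOH/CH2Cl2, 0 °C → rt; pH 5 buffer
Reagents that add atoms: none
Why: The carboxylate of 30 is deprotonated reversibly at C5 or C6, the α-sulfonyl carbanion takes bromine from CBr2F2 to give 31, and deprotonation at the other α-carbon closes episulfone 32 by 1,3-displacement of bromide before SO2 leaves cheletropically, which is a Ramberg–Bäcklund reaction with in situ halogenation, closest to the known contraction of six-membered cyclic sulfones to cyclopentenes. The ring closed is the 2,5-dihydrofuran O–C4–C5=C6–C7, formed by contraction of the oxathiane through the three-membered episulfone (3-exo-tet closure, then extrusion), and the same C5–C6 bond completes the ten-membered carbocycle. No stereocentre is created, and the alkene can only be cis because it lies in the five-membered ring. The step needs chemoselectivity for sulfone α-halogenation over reaction at the C11=C12 alkene and over β-elimination of the oxygens on C4 and C7: the halogen source gives up bromine only to carbanions and leaves the sluggish difluorocarbene, C4 and C7 carry no hydrogen, the ring C–O bonds are poorly aligned with the carbanion and would re-close by oxa-Michael addition, and the C3 carboxylate cannot enolise, so the ketal is not opened from that side.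

Step 21
Reactants: 33 dihydrofuran methyl ketal acid
Product: 34 dihydrofuran methyl ester
Conditions: Me3SiCHN2, MeOH/toluene, 0 °C
Reagents that add atoms: trimethylsilyldiazomethane, C[Si](C)(C)C=[N+]=[N-]
Why: O-Methylation of the acid with the diazoalkane in methanol is neutral and spares the now allylic, acid-labile ketal; 33 is used at once.

Step 22
Reactants: 34 dihydrofuran methyl ester
Product: 35 C8 alcohol
Conditions: Bu4NF, AcOH, THF, rt
Reagents that add atoms: none
Why: Buffered fluoride desilylation cleaves the Si–O bond without base-induced elimination at C3.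

Step 23
Reactants: 36 urocanic acid
Product: 37 methyl urocanate
Conditions: MeOH, H2SO4 (cat.), reflux
Reagents that add atoms: methanol, CO
Why: Fischer esterification masks the acid so that the imidazole nitrogen can be alkylated cleanly.

Step 24
Reactants: 37 methyl urocanate
Product: 38 methyl (E)-3-(1-methylimidazol-4-yl)acrylate
Conditions: NaH, DMF, 0 °C; MeI
Reagents that add atoms: iodomethane, CI
Why: N-Alkylation of the imidazolide should occur mainly at the nitrogen remote from the 4-substituent for steric reasons, giving the 1-methyl-4-substituted isomer, which is separated from the minor regioisomer.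

Step 25
Reactants: 38 methyl (E)-3-(1-methylimidazol-4-yl)acrylate
Product: 39 N-methylurocanic acid
Conditions: LiOH, THF/H2O, rt; HCl to pH 5
Reagents that add atoms: lithium hydroxide, [Li+].[OH-]
Why: Saponification and adjustment to the isoelectric point give the acid with the E alkene intact.

Step 26
Reactants: 35 C8 alcohol; 39 N-methylurocanic acid
Product: 40 C8 urocanate methyl ketal
Conditions: 39, DCC, DMAP, CH2Cl2/DMF, rt
Reagents that add atoms: N-methylurocanic acid (39), OC(=O)/C=C/c1cn(C)cn1
Why: Steglich esterification acylates the only free hydroxyl, C8–OH, with retention at C8.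

Step 27
Reactants: 40 C8 urocanate methyl ketal
Product: 41 target
Conditions: CSA, THF/H2O, rt
Reagents that add atoms: water, O
Why: Ketal hydrolysis under mild aqueous acid goes through the allyl-stabilised oxocarbenium ion at C4, which water captures to give the hemiketal, with C4 fixed by the bridge and C3 at its thermodynamic configuration.

**Compound list**

1 | (R)-(−)-α-phellandrene | CC1=CC[C@H](C(C)C)C=C1 | starting material
2 | trichloroacetyl chloride | ClC(Cl)(Cl)C(Cl)=O | starting material
3 | dichloroketene | ClC(Cl)=C=O | intermediate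
4 | 8,8-dichloro-5-isopropyl-2-methylbicyclo[4.2.0]oct-2-en-7-one, cis-fused, four-membered ring anti to isopropyl (C=O on C1, CCl2 on C10) | O=C1[C@@H]2[C@@H](C(C)C)CC=C(C)[C@@H]2C1(Cl)Cl | intermediate
5 | 5-isopropyl-2-methylbicyclo[4.2.0]oct-2-en-7-one, same configuration | O=C1[C@@H]2[C@@H](C(C)C)CC=C(C)[C@@H]2C1 | intermediate
6 | tert-butoxybis(dimethylamino)methane | CN(C)C(OC(C)(C)C)N(C)C | starting material
7 | enaminone, 8-[(E)-(dimethylamino)methylidene] derivative of 5 | O=C1[C@@H]2[C@@H](C(C)C)CC=C(C)[C@@H]2/C1=C\N(C)C | intermediate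
8 | ester acetal: cyclohexene with CO2Me on C1 and CH2CH(OMe)2 on C10, cis to each other and trans to the C14 isopropyl | COC(=O)[C@@H]1[C@@H](C(C)C)CC=C(C)[C@@H]1CC(OC)OC | intermediate
9 | methyl (triphenylphosphoranylidene)acetate | COC(=O)C=P(c1ccccc1)(c1ccccc1)c1ccccc1 | starting material
10 | aldehyde acetal (CHO on C1) | O=C[C@@H]1[C@@H](C(C)C)CC=C(C)[C@@H]1CC(OC)OC | intermediate
11 | (E)-enoate acetal (C1–CH=CH–CO2Me) | COC(=O)/C=C/[C@@H]1[C@@H](C(C)C)CC=C(C)[C@@H]1CC(OC)OC | intermediate
12 | saturated ester acetal (C1–CH2CH2CO2Me) | COC(=O)CC[C@@H]1[C@@H](C(C)C)CC=C(C)[C@@H]1CC(OC)OC | intermediate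
13 | ester aldehyde (C10–CH2–CHO) | COC(=O)CC[C@@H]1[C@@H](C(C)C)CC=C(C)[C@@H]1CC=O | intermediate
14 | isopropenylmagnesium bromide | CC(=C)[Mg]Br | starting material
15 | allylic alcohols, isopropenyl carbinol at C8, both C8 epimers | COC(=O)CC[C@@H]1[C@@H](C(C)C)CC=C(C)[C@@H]1CC(O)C(C)=C | intermediate
16 | isopropenyl ketone (C8 ketone) | COC(=O)CC[C@@H]1[C@@H](C(C)C)CC=C(C)[C@@H]1CC(=O)C(C)=C | intermediate
17 | (8R)-allylic alcohol | COC(=O)CC[C@@H]1[C@@H](C(C)C)CC=C(C)[C@@H]1C[C@@H](O)C(C)=C | intermediate
18 | erythro epoxy alcohol: C6–C7 epoxide with C7 methyl, epoxide O and C8–OH on the same side in the Fischer projection C6–C9, C8 epimeric to the target | COC(=O)CC[C@@H]1[C@@H](C(C)C)CC=C(C)[C@@H]1C[C@@H](O)[C@]2(C)CO2 | intermediate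
19 | threo 4-nitrobenzoate (C8 inverted, target configuration at C7 and C8) | COC(=O)CC[C@@H]1[C@@H](C(C)C)CC=C(C)[C@@H]1C[C@H](OC(=O)c2ccc(cc2)[N+](=O)[O-])[C@]3(C)CO3 | intermediate
20 | threo epoxy alcohol | COC(=O)CC[C@@H]1[C@@H](C(C)C)CC=C(C)[C@@H]1C[C@H](O)[C@]2(C)CO2 | intermediate
21 | TBS ether of 20 | COC(=O)CC[C@@H]1[C@@H](C(C)C)CC=C(C)[C@@H]1C[C@H](O[Si](C)(C)C(C)(C)C)[C@]2(C)CO2 | intermediate
22 | triphenylmethanethiol | SC(c1ccccc1)(c1ccccc1)c1ccccc1 | starting material
23 | hydroxy trityl sulfide (C6–S–CPh3, tertiary C7–OH, C8–OTBS) | COC(=O)CC[C@@H]1[C@@H](C(C)C)CC=C(C)[C@@H]1C[C@H](O[Si](C)(C)C(C)(C)C)[C@](O)(C)CSC(c2ccccc2)(c2ccccc2)c2ccccc2 | intermediate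
24 | 2-chloro-N-methoxy-N-methylacetamide | CON(C)C(=O)CCl | starting material
25 | chloro keto ester: C3 bears CO2Me and C(=O)CH2Cl (C4, C5); C3 epimers | COC(=O)C(C(=O)CCl)C[C@@H]1[C@@H](C(C)C)CC=C(C)[C@@H]1C[C@H](O[Si](C)(C)C(C)(C)C)[C@](O)(C)CSC(c2ccccc2)(c2ccccc2)c2ccccc2 | intermediate
26 | chloro keto thiol (C6–SH) | COC(=O)C(C(=O)CCl)C[C@@H]1[C@@H](C(C)C)CC=C(C)[C@@H]1C[C@H](O[Si](C)(C)C(C)(C)C)[C@](O)(C)CS | intermediate
27 | hemiketal of the eleven-membered cyclic sulfide (C7–O–C4 bridge, C4–OH; C3 epimers) | COC(=O)C1C[C@@H]2[C@@H](C(C)C)CC=C(C)[C@@H]2C[C@H](O[Si](C)(C)C(C)(C)C)[C@]2(C)CSC[C@@]1(O)O2 | intermediate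
28 | bridged 1,4-oxathiane methyl ketal (C4–OMe and C7–CH3 on the outer faces; C3 as in the target) | COC(=O)[C@@H]1C[C@@H]2[C@@H](C(C)C)CC=C(C)[C@@H]2C[C@H](O[Si](C)(C)C(C)(C)C)[C@]2(C)CSC[C@@]1(OC)O2 | intermediate
29 | bridged oxathiane S,S-dioxide methyl ester | COC(=O)[C@@H]1C[C@@H]2[C@@H](C(C)C)CC=C(C)[C@@H]2C[C@H](O[Si](C)(C)C(C)(C)C)[C@]2(C)CS(=O)(=O)C[C@@]1(OC)O2 | intermediate
30 | bridged oxathiane S,S-dioxide acid (key-step precursor; C4 methyl ketal, C8 OTBS, C3 CO2H) | OC(=O)[C@@H]1C[C@@H]2[C@@H](C(C)C)CC=C(C)[C@@H]2C[C@H](O[Si](C)(C)C(C)(C)C)[C@]2(C)CS(=O)(=O)C[C@@]1(OC)O2 | intermediate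
31 | α-bromo sulfone (drawn as the C6 bromide; the C5 bromide leads to the same episulfone; CHBr configuration not defined) | OC(=O)[C@@H]1C[C@@H]2[C@@H](C(C)C)CC=C(C)[C@@H]2C[C@H](O[Si](C)(C)C(C)(C)C)[C@]2(C)C(Br)S(=O)(=O)C[C@@]1(OC)O2 | intermediate
32 | episulfone (thiirane 1,1-dioxide cis-fused across C5–C6; the two transient centres are lost with SO2) | OC(=O)[C@@H]1C[C@@H]2[C@@H](C(C)C)CC=C(C)[C@@H]2C[C@H](O[Si](C)(C)C(C)(C)C)[C@]2(C)C3C(S3(=O)=O)[C@@]1(OC)O2 | intermediate
33 | dihydrofuran methyl ketal acid (key-step product; C5=C6, C8 OTBS) | OC(=O)[C@@H]1C[C@@H]2[C@@H](C(C)C)CC=C(C)[C@@H]2C[C@H](O[Si](C)(C)C(C)(C)C)[C@]2(C)C=C[C@@]1(OC)O2 | intermediate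
34 | dihydrofuran methyl ketal methyl ester (C8 OTBS) | COC(=O)[C@@H]1C[C@@H]2[C@@H](C(C)C)CC=C(C)[C@@H]2C[C@H](O[Si](C)(C)C(C)(C)C)[C@]2(C)C=C[C@@]1(OC)O2 | intermediate
35 | C8 alcohol (methyl ketal, methyl ester) | COC(=O)[C@@H]1C[C@@H]2[C@@H](C(C)C)CC=C(C)[C@@H]2C[C@H](O)[C@]2(C)C=C[C@@]1(OC)O2 | intermediate
36 | urocanic acid | OC(=O)/C=C/c1c[nH]cn1 | starting material
37 | methyl urocanate | COC(=O)/C=C/c1c[nH]cn1 | intermediate
38 | methyl (E)-3-(1-methylimidazol-4-yl)acrylate | COC(=O)/C=C/c1cn(C)cn1 | intermediate
39 | N-methylurocanic acid, (E)-3-(1-methylimidazol-4-yl)acrylic acid | OC(=O)/C=C/c1cn(C)cn1 | intermediate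
40 | C8 N-methylurocanate, C4 methyl ketal | COC(=O)[C@@H]1C[C@@H]2[C@@H](C(C)C)CC=C(C)[C@@H]2C[C@H](OC(=O)/C=C/c3cn(C)cn3)[C@]2(C)C=C[C@@]1(OC)O2 | intermediate
41 | CNP0113846.1 | COC(=O)[C@@H]1C[C@@H]2[C@@H](C(C)C)CC=C(C)[C@@H]2C[C@H](OC(=O)/C=C/c2cn(C)cn2)[C@]2(C)C=C[C@@]1(O)O2 | target

**Step count and risks**

Total step count: 27. Longest linear sequence: 24 (steps 1–22, 26 and 27; steps 23–25 make the side-chain acid).

Steps most likely to fail:

1. Step 20 (Ramberg–Bäcklund contraction). The α-sulfonyl carbanion at C5 may expel the C4 methoxide or open the ring by β-elimination faster than it is brominated, or the carbene from the halogen source may add to the C11=C12 alkene. Fallback: the halogen is put in by a separate aprotic step and only then is the elimination started. Acid 30 is converted with LDA (2.2 equiv, THF, −78 °C) into the carboxylate/α-sulfonyl dianion and chlorinated with hexachloroethane to the α-chloro sulfone acid F1 (drawn as the C6 chloride; the C5 isomer serves equally), which is isolated. KOt-Bu in THF at 0 °C then closes the episulfone, SO2 is lost, and the route is rejoined at acid 33.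

2. Step 17 (closure of the eleven-membered ring). Intermolecular S-alkylation to oligomers, or O-alkylation of the keto ester enolate by the chloride, may outrun ring closure. Fallback: a twelve-membered ring is closed through a sulfur–sulfur bond and one sulfur is then removed. Chloride 25 is treated with Ph3CSH and i-Pr2NEt to give the bis(trityl sulfide) F2. Iodine in CH2Cl2/MeOH at high dilution removes both trityl groups oxidatively and gives the cyclic disulfide F3; no thiolate is formed, so the C5 sulfur cannot attack the ester. P(NEt2)3 in benzene then extrudes one sulfur (the C6 thiolate attacks the activated C5 of the thiophosphonium intermediate) to give hemiketal 27, which is ketalised with PPTS/MeOH as in step 17 to reach 28.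

3. Step 16 (C-acylation at C3). Proton transfer from the acidic α-chloro amide to the enolate, or reaction of the C7 alkoxide with the reagent, may compete with C-acylation. Fallback: a neutral silyl ketene acetal is acylated instead of the lithium enolate. Compound 23 is treated with LDA (2.2 equiv) and Me3SiCl at −78 °C to give the O-silylated ketene acetal F4, which reacts with chloroacetyl chloride in CH2Cl2 (acylation of a ketene silyl acetal by an acid chloride). Mild acidic work-up removes the C7 trimethylsilyl ether and returns chloro keto ester 25.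

**Further compounds**

F1 | step 20 | α-chloro sulfone acid (C6 chloride of 30) | OC(=O)[C@@H]1C[C@@H]2[C@@H](C(C)C)CC=C(C)[C@@H]2C[C@H](O[Si](C)(C)C(C)(C)C)[C@]2(C)C(Cl)S(=O)(=O)C[C@@]1(OC)O2
F2 | step 17 | bis(trityl sulfide) keto ester (C5–S–CPh3 and C6–S–CPh3) | COC(=O)C(C(=O)CSC(c2ccccc2)(c2ccccc2)c2ccccc2)C[C@@H]1[C@@H](C(C)C)CC=C(C)[C@@H]1C[C@H](O[Si](C)(C)C(C)(C)C)[C@](O)(C)CSC(c2ccccc2)(c2ccccc2)c2ccccc2
F3 | step 17 | twelve-membered cyclic disulfide (C5–S–S–C6, C4 ketone, C7–OH) | COC(=O)C1C[C@@H]2[C@@H](C(C)C)CC=C(C)[C@@H]2C[C@H](O[Si](C)(C)C(C)(C)C)[C@](O)(C)CSSCC1=O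
F4 | step 16 | methyl trimethylsilyl ketene acetal of 23 with C7–OSiMe3 | COC(O[Si](C)(C)C)=CC[C@@H]1[C@@H](C(C)C)CC=C(C)[C@@H]1C[C@H](O[Si](C)(C)C(C)(C)C)[C@](O[Si](C)(C)C)(C)CSC(c2ccccc2)(c2ccccc2)c2ccccc2
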